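**Plan**

Locants: C1 = C(OH)(C7H2OBz), C2 = CH(OBz), C3=C4, C5 = CH(OBz), C6 = CH(OH). The target is (1R,2R,5R,6S), and neighbouring ring oxygens are all trans.
Cuts: first the three benzoates and a C1/C6 acetonide; then C7H2OH goes back to CO2H and C2–O back to C2–B. Last, C1–C2 is cut while C4 is rejoined to the carboxyl oxygen (retro Ireland–Claisen), which opens the carbocycle to a δ-lactone.
Enabling feature: with C7 as a carboxyl, C7–C1(O)–C2–C3=C4 is a γ,δ-unsaturated α-oxy acid, and C1 and C4 stand 1,4 in the ring, bridged by C6–C5. The allyl ester is therefore the six-membered lactone ring O–C7–C1–C6–C5–C4, the 6,2-lactone of D-glucuronic acid lengthened by one carbon at its aldehyde end.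
Forward: glucose diacetonide, O3 ether, free sugar, alkyne, oxidative lactonisation, acetonide, E-alkenylboronate, [3,3] shift that closes the only carbocycle; then C–B oxidation, reduction, ether cleavage, tribenzoylation, ketal hydrolysis.
Stereochemistry: C5 and C6 are C3 and C4 of D-glucose, untouched. C2 of glucose (the C4–O centre) is spent to set C1 by chirality transfer. The E-alkene in a forced boat sets C2. C5 of glucose is erased by enolisation.

Key step: step 7

Remark: lactols 3 and 5 are drawn with an undefined anomeric centre; this centre is lost in the next transformation and has no consequence.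

**Route**

Step 1
Reactants: 1 1,2:5,6-di-O-isopropylidene-α-D-glucofuranose
Product: 2 1,2:5,6-di-O-isopropylidene-3-O-(2-naphthylmethyl)-α-D-glucofuranose
Conditions: NaH, 2-(bromomethyl)naphthalene, DMF, 0 °C to rt
Reagents that add atoms: 2-(bromomethyl)naphthalene, BrCc1ccc2ccccc2c1
Why: Williamson etherification of the only free hydroxyl (O3 of glucose, the later O5); the naphthylmethyl ether should outlast aqueous acid, base, silylation and hydride and still leave with DDQ without touching an alkene.

Step 2
Reactants: 2 1,2:5,6-di-O-isopropylidene-3-O-(2-naphthylmethyl)-α-D-glucofuranose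
Product: 3 3-O-(2-naphthylmethyl)-D-glucopyranose
Conditions: Amberlite IR-120 (H+ form), H2O/1,4-dioxane, 75 °C
Reagents that add atoms: none
Why: Acid-catalysed acetal hydrolysis frees the lactol and the other hydroxyls while the arylmethyl ether stays and no stereocentre is touched.

Step 3
Reactants: 3 3-O-(2-naphthylmethyl)-D-glucopyranose
Product: 4 1,2-dideoxy-4-O-(2-naphthylmethyl)-D-gluco-hept-1-ynitol
Conditions: dimethyl (1-diazo-2-oxopropyl)phosphonate, K2CO3, MeOH, rt to 45 °C
Reagents that add atoms: dimethyl (1-diazo-2-oxopropyl)phosphonate, CC(=O)C(=[N+]=[N-])P(=O)(OC)OC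
Why: Seyferth–Gilbert homologation in its Ohira–Bestmann form acts on the open-chain aldehyde in equilibrium with the lactol, tolerates free hydroxyls because methanol is the solvent, and adds the carbon that becomes C2.

Step 4
Reactants: 4 1,2-dideoxy-4-O-(2-naphthylmethyl)-D-gluco-hept-1-ynitol
Product: 6 δ-lactone diol 6,7-dideoxy-4-O-(2-naphthylmethyl)-L-gulo-hept-6-ynono-1,5-lactone, via pyranose lactol 5 (not isolated)
Conditions: TEMPO (cat.), PhI(OAc)2 (2.2 equiv), MeCN/CH2Cl2, rt
Reagents that add atoms: none
Why: Oxoammonium oxidation picks the primary alcohol, the aldehyde can close only to the six-membered lactol on the propargylic hydroxyl because the γ-oxygen carries the naphthylmethyl group, and a second oxidation gives the δ-lactone (oxidative lactonisation of a 1,5-diol).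

Step 5
Reactants: 6 δ-lactone diol
Product: 7 6,7-dideoxy-2,3-O-isopropylidene-4-O-(2-naphthylmethyl)-L-gulo-hept-6-ynono-1,5-lactone
Conditions: 2,2-dimethoxypropane, camphorsulfonic acid (cat.), acetone, rt
Reagents that add atoms: 2,2-dimethoxypropane, COC(C)(C)OC
Why: The two remaining hydroxyls (erythro O4/O5 pair of glucose, the later O6 and O1) are cis on the lactone ring, so transketalisation closes a cis-fused dioxolane.

Step 6
Reactants: 7 alkynyl lactone acetonide
Product: 8 (E)-6,7-dideoxy-2,3-O-isopropylidene-4-O-(2-naphthylmethyl)-7-(4,4,5,5-tetramethyl-1,3,2-dioxaborolan-2-yl)-L-gulo-hept-6-enono-1,5-lactone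
Conditions: pinacolborane, Cp2Zr(H)Cl (10 mol %), Et3N (10 mol %), CH2Cl2, 40 °C
Reagents that add atoms: pinacolborane, B1OC(C)(C)C(C)(C)O1
Why: Zirconium-catalysed syn hydroboration of the terminal alkyne puts boron on the terminal carbon and should give only the E-alkenylboronate, the geometry that is later translated into C2.

Step 7
Reactants: 8 E-alkenylboronate lactone
Product: 10 tert-butyldimethylsilyl cyclohex-3-ene-1-carboxylate with O1/O6 trans-fused isopropylidene ketal; C2–B(pin) and C5–O-naphthylmethyl; C7 with B and O6 on one face; O1 with O5 on the other, via silyl ketene acetal 9 (not isolated)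
Conditions: TBSCl, KN(SiMe3)2 (added last), THF/DMPU, −78 °C to rt; then PhMe, 90–100 °C
Reagents that add atoms: tert-butyldimethylsilyl chloride, CC(C)(C)[Si](C)(C)Cl
Why: KN(SiMe3)2 removes the C1–H next to the lactone carbonyl and TBSCl, already present, traps the enolate on oxygen as the endocyclic silyl ketene acetal 9, in which O–C7(OTBS)=C1 and C4–C3=C2 form an allyl vinyl ether that on heating undergoes a concerted suprafacial [3,3] shift: C1–C2 forms, C4–O breaks and the alkene moves to C3=C4. It is an Ireland–Claisen rearrangement; the closest known cases are the ring contraction of 6-alkenyl δ-lactones and 6-alkenyl-1,4-dioxan-2-ones through their silyl ketene acetals to cyclohexene- and dihydropyran-carboxylic acids, the thermal Claisen route from glycals bearing a vinyl group at C5 to carbasugar aldehydes, and Claisen rearrangements of 3-borylallyl alcohol derivatives to α-substituted allylboronates. The cyclohexene closes by lactone-to-carbocycle transposition: the termini C4 and C1 are already tied by C5–C6, so the six-atom array must fold as a boat (a bicyclo[2.2.2]octane-like transition state), the only fold that gives a cis alkene inside a six-membered ring. C1 is controlled by the C4 stereocentre (C2 of glucose): the alkenyl arm stands on one face of the lactone and can reach C1 only from that face, so C2 bonds there, C7 is left cis and O1 trans to O6, and the chirality of C4 is consumed. C2 is controlled by the alkene geometry: in the boat the outer (E) substituent on C2 ends cis to C7 and trans to O1, so the E-boronate gives the C2 configuration of the target, while C5 and C6 are spectators. The step needs O-silylation to outrun β-elimination of O6 from the enolate, which the in situ quench and the cis-fused dioxolane (C6–O held near the enolate plane, poor overlap) should secure, and it needs an allyl terminus that survives base and heat, which the pinacol boronate provides better than an acid-labile enol ether.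

Step 8
Reactants: 10 silyl ester allylboronate
Product: 11 hydroxy acid (C7 = CO2H; C2–OH; O1/O6 ketal; C5–O-naphthylmethyl; configuration as in 10)
Conditions: 30% aq H2O2, 2 M aq NaOH, THF, 0 °C; then cold 1 M HCl to pH 4
Reagents that add atoms: hydrogen peroxide, OO
Why: Hydroperoxide adds to boron and the 1,2-shift of C2 from boron to oxygen proceeds with retention, so C2–B becomes C2–OH on the same face, while hydroxide cleaves the labile silyl ester.

Step 9
Reactants: 11 hydroxy acid
Product: 12 diol (C7H2OH; C2–OH; O1/O6 ketal; C5–O-naphthylmethyl)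
Conditions: LiAlH4, THF, 0 °C to reflux; aqueous work-up
Reagents that add atoms: none
Why: LiAlH4 reduces the carboxylate to the primary alcohol and leaves the ketal, the ether and the isolated alkene alone.

Step 10
Reactants: 12 diol
Product: 13 triol (C7H2OH; C2–OH; C5–OH; O1/O6 ketal)
Conditions: DDQ, CH2Cl2/H2O, 0 °C to rt
Reagents that add atoms: none
Why: Oxidative cleavage of the electron-rich arylmethyl ether (hydride abstraction by DDQ, then hydrolysis of the oxocarbenium ion) should be much faster than oxidation of the unactivated cyclohexenols.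

Step 11
Reactants: 13 triol
Product: 14 tribenzoate ketal (O2, O5 and O7 benzoylated; O1/O6 isopropylidene)
Conditions: BzCl (4 equiv), DMAP (cat.), pyridine, 0 °C to rt
Reagents that add atoms: benzoyl chloride, O=C(Cl)c1ccccc1
Why: DMAP-catalysed acylation esterifies the three free hydroxyls at once, while O1 and O6 are locked in the ketal, so the ester pattern of the target needs no selectivity.

Step 12
Reactants: 14 tribenzoate ketal
Product: 15 [(1R,2R,5R,6S)-2,5-bis(benzoyloxy)-1,6-dihydroxycyclohex-3-en-1-yl]methyl benzoate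
Conditions: TFA/H2O, CH2Cl2, 0 °C
Reagents that add atoms: none
Why: The strained trans-fused dioxolane should hydrolyse under mild acid, conditions under which benzoates are neither cleaved nor prone to migrate.

**Compound list**

1 | 1,2:5,6-di-O-isopropylidene-α-D-glucofuranose | CC1(C)O[C@H]2O[C@H]([C@H]3COC(C)(C)O3)[C@H](O)[C@H]2O1 | starting material
2 | 1,2:5,6-di-O-isopropylidene-3-O-(2-naphthylmethyl)-α-D-glucofuranose | CC1(C)O[C@H]2O[C@H]([C@H]3COC(C)(C)O3)[C@H](OCc3ccc4ccccc4c3)[C@H]2O1 | intermediate
3 | 3-O-(2-naphthylmethyl)-D-glucopyranose | OC[C@H]1OC(O)[C@H](O)[C@@H](OCc2ccc3ccccc3c2)[C@@H]1O | intermediate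
4 | 1,2-dideoxy-4-O-(2-naphthylmethyl)-D-gluco-hept-1-ynitol | C#C[C@H](O)[C@@H](OCc1ccc2ccccc2c1)[C@H](O)[C@H](O)CO | intermediate
5 | 6,7-dideoxy-4-O-(2-naphthylmethyl)-L-gulo-hept-6-ynopyranose (lactol, not isolated) | C#C[C@@H]1OC(O)[C@@H](O)[C@@H](O)[C@@H]1OCc1ccc2ccccc2c1 | intermediate
6 | 6,7-dideoxy-4-O-(2-naphthylmethyl)-L-gulo-hept-6-ynono-1,5-lactone | C#C[C@@H]1OC(=O)[C@@H](O)[C@@H](O)[C@@H]1OCc1ccc2ccccc2c1 | intermediate
7 | 6,7-dideoxy-2,3-O-isopropylidene-4-O-(2-naphthylmethyl)-L-gulo-hept-6-ynono-1,5-lactone | C#C[C@@H]1OC(=O)[C@H]2OC(C)(C)O[C@H]2[C@@H]1OCc1ccc2ccccc2c1 | intermediate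
8 | (E)-7-(pinacolatoboryl)hept-6-enono-1,5-lactone derived from 7 | CC1(C)OB(/C=C/[C@@H]2OC(=O)[C@H]3OC(C)(C)O[C@H]3[C@@H]2OCc2ccc3ccccc3c2)OC1(C)C | intermediate
9 | endocyclic tert-butyldimethylsilyl ketene acetal of 8 (not isolated) | CC1(C)OB(/C=C/[C@@H]2OC(O[Si](C)(C)C(C)(C)C)=C3OC(C)(C)O[C@H]3[C@@H]2OCc2ccc3ccccc3c2)OC1(C)C | intermediate
10 | silyl cyclohex-3-ene-1-carboxylate with C2–B(pin), C5–O-naphthylmethyl, O1/O6 trans-fused ketal | CC(C)(C)[Si](C)(C)OC(=O)[C@@]12OC(C)(C)O[C@H]1[C@H](OCc1ccc3ccccc3c1)C=C[C@H]2B1OC(C)(C)C(C)(C)O1 | intermediate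
11 | hydroxy acid (C2–OH, C7 = CO2H) | OC(=O)[C@@]12OC(C)(C)O[C@H]1[C@H](OCc1ccc3ccccc3c1)C=C[C@H]2O | intermediate
12 | diol (C2–OH, C7H2OH) | OC[C@@]12OC(C)(C)O[C@H]1[C@H](OCc1ccc3ccccc3c1)C=C[C@H]2O | intermediate
13 | triol (C2–OH, C5–OH, C7H2OH) | OC[C@@]12OC(C)(C)O[C@H]1[C@H](O)C=C[C@H]2O | intermediate
14 | tribenzoate ketal | O=C(OC[C@@]12OC(C)(C)O[C@H]1[C@H](OC(=O)c1ccccc1)C=C[C@H]2OC(=O)c1ccccc1)c1ccccc1 | intermediate
15 | [(1R,2R,5R,6S)-2,5-bis(benzoyloxy)-1,6-dihydroxycyclohex-3-en-1-yl]methyl benzoate | O=C(OC[C@]1(O)[C@H](OC(=O)c2ccccc2)C=C[C@@H](OC(=O)c2ccccc2)[C@@H]1O)c1ccccc1 | target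

**Step count**

Total step count: 12. Longest linear sequence: 12 steps (1 to 15).

**Steps most likely to fail**

Step 7.
- What may go wrong: the enolate may fragment by β-elimination of the ketal oxygen on C6 before it is silylated. The ketene acetal may also fail to reach the strained boat and decompose or lose silicon on heating.
- Fallback: the ring is closed by ring-closing metathesis and C1–C2 is made by an aldol reaction. It sets out from 3 and comes back at 12.
- NaIO4 cleaves the only free glycol of pyranose 3 (C1–C2 of the sugar), and aqueous NaHCO3 removes the resulting formate to give 2-O-(2-naphthylmethyl)-D-arabinopyranose F1.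
- Wittig methylenation with Ph3P=CH2 gives 1,2-dideoxy-3-O-(2-naphthylmethyl)-D-arabino-hex-1-enitol F2.
- TEMPO/PhI(OAc)2 in aqueous MeCN gives 5,6-dideoxy-4-O-(2-naphthylmethyl)-D-lyxo-hex-5-enonic acid F3.
- 2,2-Dimethoxypropane, MeOH and TsOH give its methyl ester 2,3-acetonide F4.
- LiN(iPr)2 at −78 °C and then acrolein give the aldol adduct F5. The aldehyde should enter anti to the side chain on the dioxolane, which sets C1. The C2 epimers are separated.
- The second-generation Grubbs catalyst in CH2Cl2 closes the cyclohexene to the hydroxy methyl ester F6.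
- LiAlH4 gives 12.

Step 3.
- What may go wrong: homologation may be slow because little open-chain aldehyde is present. Base-induced epimerisation next to the aldehyde and β-elimination of the naphthylmethoxy group could then take over.
- Fallback: a non-basic olefination followed by a Fritsch–Buttenberg–Wiechell type rearrangement. It sets out from 3 and comes back at 4.
- (Dibromomethyl)triphenylphosphonium bromide and Zn in refluxing 1,4-dioxane convert the lactol into the 1,1-dibromoalkene tetraol F7.
- Excess n-BuLi in THF at −78 °C turns F7 into alkyne 4.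

Step 8.
- What may go wrong: boron may be lost without C–O bond formation. The possible pathways are β-elimination toward the ketal oxygen on C1, vinylogous elimination toward O5, allylic shift of boron, and protodeboronation of the hindered ate complex.
- Fallback: the C2–O bond is made before the rearrangement. It sets out from 8 and comes back at 13.
- Cu(OAc)2 and Et3N in 4-methoxybenzyl alcohol couple the alkenylboronate with retention of geometry to give the E-enol ether lactone F8.
- The silylation and heating of step 7 lead through the silyl ketene acetal F9 to the silyl ester F10. The donor oxygen on the allyl terminus should also speed up the [3,3] shift.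
- LiAlH4 gives the primary alcohol F11.
- DDQ removes both arylmethyl ethers to give 13.

**Further compounds**

F1 | step 7 | 2-O-(2-naphthylmethyl)-D-arabinopyranose | OC1OC[C@@H](O)[C@@H](O)[C@@H]1OCc1ccc2ccccc2c1
F2 | step 7 | 1,2-dideoxy-3-O-(2-naphthylmethyl)-D-arabino-hex-1-enitol | C=C[C@@H](OCc1ccc2ccccc2c1)[C@H](O)[C@H](O)CO
F3 | step 7 | 5,6-dideoxy-4-O-(2-naphthylmethyl)-D-lyxo-hex-5-enonic acid | OC(=O)[C@@H](O)[C@@H](O)[C@H](OCc1ccc2ccccc2c1)C=C
F4 | step 7 | methyl 5,6-dideoxy-2,3-O-isopropylidene-4-O-(2-naphthylmethyl)-D-lyxo-hex-5-enoate | COC(=O)[C@H]1OC(C)(C)O[C@H]1[C@H](OCc1ccc2ccccc2c1)C=C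
F5 | step 7 | aldol adduct of F4 with acrolein (C1 quaternary, C2–OH, two vinyl groups) | COC(=O)[C@@]1([C@H](O)C=C)OC(C)(C)O[C@H]1[C@H](OCc1ccc2ccccc2c1)C=C
F6 | step 7 | methyl ester of 11 | COC(=O)[C@@]12OC(C)(C)O[C@H]1[C@H](OCc1ccc3ccccc3c1)C=C[C@H]2O
F7 | step 3 | 1,1-dibromo-1,2-dideoxy-4-O-(2-naphthylmethyl)-D-gluco-hept-1-enitol | BrC(Br)=C[C@H](O)[C@@H](OCc1ccc2ccccc2c1)[C@H](O)[C@H](O)CO
F8 | step 8 | (E)-7-(4-methoxybenzyloxy)hept-6-enono-1,5-lactone analogue of 8 | COc1ccc(CO/C=C/[C@@H]2OC(=O)[C@H]3OC(C)(C)O[C@H]3[C@@H]2OCc2ccc3ccccc3c2)cc1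
F9 | step 8 | silyl ketene acetal of F8 | COc1ccc(CO/C=C/[C@@H]2OC(O[Si](C)(C)C(C)(C)C)=C3OC(C)(C)O[C@H]3[C@@H]2OCc2ccc3ccccc3c2)cc1
F10 | step 8 | silyl cyclohexenecarboxylate with C2–O-(4-methoxybenzyl) | CC(C)(C)[Si](C)(C)OC(=O)[C@@]12OC(C)(C)O[C@H]1[C@H](OCc1ccc3ccccc3c1)C=C[C@H]2OCc1ccc(OC)cc1
F11 | step 8 | primary alcohol from F10 | OC[C@@]12OC(C)(C)O[C@H]1[C@H](OCc1ccc3ccccc3c1)C=C[C@H]2OCc1ccc(OC)cc1
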